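The cyclohexenone ring is taken apart into a cyclopropane (C3a–C4–C5, with an alkenyl group on the future quaternary C3a), carbon monoxide (C6) and an alkyne (C7≡C7a). A rhodium-catalysed carbonylative [(3+2)+1] cycloaddition of a silyl-ether-tethered 1-yne-vinylcyclopropane closes this ring in one operation, forming C3a–C7a and C5–C6 (and C6–C7) and setting the quaternary centre. It exploits that C4–C5 is a bare ethano bridge between quaternary C3a and the C6 carbonyl of a β-oxygenated enone. The precursor is an acyclic alkynylsilyl ether of a cyclopropylcarbinol. Afterwards the C7a–Si bond is oxidised, the freed alcohol closes the tetrahydrofuran, the alkenyl group is transposed to allyl and the C5 methoxy group is added.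

Key step: step 7

Remark: atom numbers follow the benzofuranone skeleton of the target (O1, C2 aryl, C3 methyl, C3a allyl, C4, C5 methoxy, C6 carbonyl, C7, C7a) and are used for all intermediates.

Step 1
Reactants: 1 (S)-but-3-yn-2-ol
Product: 2 (S)-but-3-yn-2-yl methanesulfonate
Conditions: MsCl, Et3N, CH2Cl2, −78 → 0 °C
Reagents that add atoms: methanesulfonyl chloride, CS(=O)(=O)Cl
Why: O-sulfonylation (mesylation) of the propargylic alcohol leaves the stereocentre untouched and provides the leaving group for the SN2′ step.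

Step 2
Reactants: 2 (S)-but-3-yn-2-yl methanesulfonate
Product: 3 (aR)-tributyl(buta-1,2-dien-1-yl)stannane
Conditions: Bu3SnH, LiN(i-Pr)2, THF, 0 °C; CuBr·SMe2, −78 °C; then 2, −78 °C
Reagents that add atoms: tributyltin hydride, CCCC[SnH](CCCC)CCCC
Why: The stannylcopper reagent should displace the propargylic mesylate in an anti SN2′ reaction, so that the S centre is translated into the aR (M) allene axis.

Step 3
Reactants: 3 (aR)-tributyl(buta-1,2-dien-1-yl)stannane; 4 3,4,5-trimethoxybenzaldehyde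
Product: 5 (1R,2S)-2-methyl-1-(3,4,5-trimethoxyphenyl)but-3-yn-1-ol
Conditions: BF3·OEt2, CH2Cl2, −78 °C; aq. NaHCO3
Reagents that add atoms: none
Why: Lewis-acid-promoted SE2′ addition of the allenylstannane to the aldehyde should run anti to tin through an open antiperiplanar transition state, which fixes the methyl-bearing centre (2S, net retention relative to 2) and gives the syn relationship to the new carbinol centre (1R).

Step 4
Reactants: 5 (1R,2S)-2-methyl-1-(3,4,5-trimethoxyphenyl)but-3-yn-1-ol; 6 tert-butyl(dimethyl)(prop-2-en-1-yloxy)silane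
Product: 8 (1R,2S,4E)-6-{[tert-butyl(dimethyl)silyl]oxy}-2-methyl-3-methylidene-1-(3,4,5-trimethoxyphenyl)hex-4-en-1-ol, via 2-substituted buta-1,3-diene 7 (not isolated)
Conditions: second-generation Grubbs catalyst (5 mol %), ethene (1 atm), CH2Cl2, rt; then 6 (3 equiv), N2, 40 °C
Reagents that add atoms: ethene, C=C
Why: Enyne metathesis of the terminal alkyne with ethene gives the 2-substituted butadiene, whose unhindered monosubstituted alkene should then undergo E-selective olefin cross-metathesis with the allyl silyl ether while the 1,1-disubstituted alkene and both stereocentres stay untouched.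

Step 5
Reactants: 8 (1R,2S,4E)-6-{[tert-butyl(dimethyl)silyl]oxy}-2-methyl-3-methylidene-1-(3,4,5-trimethoxyphenyl)hex-4-en-1-ol
Product: 9 (1R,2S)-2-{1-[(1E)-3-{[tert-butyl(dimethyl)silyl]oxy}prop-1-en-1-yl]cyclopropyl}-1-(3,4,5-trimethoxyphenyl)propan-1-ol
Conditions: Et2Zn, CH2I2, CH2Cl2, −10 → 0 °C
Reagents that add atoms: diiodomethane, ICI
Why: Simmons–Smith cyclopropanation should be delivered by the zinc alkoxide of the homoallylic hydroxyl group to the nearby, more electron-rich 1,1-disubstituted alkene, giving the vinylcyclopropane without creating a stereocentre (the two ring CH2 groups are equivalent).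

Step 6
Reactants: 9 (1R,2S)-2-{1-[(1E)-3-{[tert-butyl(dimethyl)silyl]oxy}prop-1-en-1-yl]cyclopropyl}-1-(3,4,5-trimethoxyphenyl)propan-1-ol
Product: 11 {[(1R,2S)-2-{1-[(1E)-3-{[tert-butyl(dimethyl)silyl]oxy}prop-1-en-1-yl]cyclopropyl}-1-(3,4,5-trimethoxyphenyl)propyl]oxy}(ethynyl)di(propan-2-yl)silane, via chlorosilyl ether 10 (not isolated)
Conditions: i-Pr2SiCl2, imidazole, CH2Cl2, 0 °C; then HC≡CMgBr, THF, 0 °C → rt
Reagents that add atoms: dichlorodi(propan-2-yl)silane, CC(C)[Si](Cl)(Cl)C(C)C; ethynylmagnesium bromide, C#C[Mg]Br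
Why: Silylation of the secondary alcohol with one Si–Cl bond of the dichlorosilane followed by substitution of the second chloride by the alkynyl Grignard reagent installs the temporary silicon tether that carries the alkyne.

Step 7
Reactants: 11 {[(1R,2S)-2-{1-[(1E)-3-{[tert-butyl(dimethyl)silyl]oxy}prop-1-en-1-yl]cyclopropyl}-1-(3,4,5-trimethoxyphenyl)propyl]oxy}(ethynyl)di(propan-2-yl)silane
Product: 12 (3R,4S,4aR)-4a-[(1E)-3-{[tert-butyl(dimethyl)silyl]oxy}prop-1-en-1-yl]-4-methyl-1,1-di(propan-2-yl)-3-(3,4,5-trimethoxyphenyl)-1,3,4,4a,5,6-hexahydro-7H-2,1-benzoxasilin-7-one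
Conditions: [Rh(CO)2Cl]2 (5 mol %), CO (0.2 atm in N2), toluene, 80 °C
Reagents that add atoms: carbon monoxide, [C-]#[O+]
Why: Monovalent rhodium coordinates the alkenyl group and inserts into the adjacent cyclopropane bond C3a–C5 to give a (π-allyl)(σ-alkyl) complex of trivalent rhodium, the tethered alkyne inserts at the allyl terminus C3a (bond C3a–C7a), CO inserts into the Rh–C5 bond (bond C5–C6) and reductive elimination joins C6 to C7. The closest known reaction type is the rhodium-catalysed carbonylative [(3+2)+1] cycloaddition of 1-yne-vinylcyclopropanes with CO (homologous Pauson–Khand reaction), applied here to a silyl ether tether. The six-membered C–Si–O ring closes in the alkyne insertion (exo mode fixed by the tether) and the cyclohexenone closes by CO insertion followed by C–C reductive elimination. The only new stereocentre, quaternary C3a, is controlled by the C2 and C3 stereocentres of the tether: in the insertion transition state the C3 methyl and C2 aryl groups should lie on the face away from the rhodacycle arm C4–C5–Rh, which places the small alkenyl group cis to both. The step needs cleavage of the proximal and not the distal cyclopropane bond, which π-allyl formation with the alkenyl group secures, and CO uptake instead of direct [3+2] closure, which the CO atmosphere secures.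

Step 8
Reactants: 12 (3R,4S,4aR)-4a-[(1E)-3-{[tert-butyl(dimethyl)silyl]oxy}prop-1-en-1-yl]-4-methyl-1,1-di(propan-2-yl)-3-(3,4,5-trimethoxyphenyl)-1,3,4,4a,5,6-hexahydro-7H-2,1-benzoxasilin-7-one
Product: 13 (4R)-4-[(1E)-3-hydroxyprop-1-en-1-yl]-4-[(1R,2S)-1-hydroxy-1-(3,4,5-trimethoxyphenyl)propan-2-yl]cyclohexane-1,3-dione
Conditions: Bu4NF, KHCO3, 30% aq. H2O2, THF/MeOH, 40 °C
Reagents that add atoms: hydrogen peroxide, OO
Why: Tamao–Fleming oxidation of the alkenyl(alkoxy)dialkylsilane replaces the C7a–Si bond by C7a–O, the resulting enol being the 1,3-diketone, while fluoride also cleaves the Si–O1 linkage and the tert-butyldimethylsilyl ether.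

Step 9
Reactants: 13 (4R)-4-[(1E)-3-hydroxyprop-1-en-1-yl]-4-[(1R,2S)-1-hydroxy-1-(3,4,5-trimethoxyphenyl)propan-2-yl]cyclohexane-1,3-dione
Product: 14 (2R,3S,3aR)-3a-[(1E)-3-hydroxyprop-1-en-1-yl]-3-methyl-2-(3,4,5-trimethoxyphenyl)-3,3a,4,5-tetrahydro-1-benzofuran-6(2H)-one
Conditions: PPTS (10 mol %), 4 Å molecular sieves, toluene, 60 °C
Reagents that add atoms: none
Why: Acid-catalysed condensation of the benzylic hydroxyl group with the 1,3-diketone (vinylogous ester formation) can close only the five-membered ring onto the C7a carbonyl and breaks no bond to C2, so the cis aryl/methyl relationship is kept.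

Step 10
Reactants: 14 (2R,3S,3aR)-3a-[(1E)-3-hydroxyprop-1-en-1-yl]-3-methyl-2-(3,4,5-trimethoxyphenyl)-3,3a,4,5-tetrahydro-1-benzofuran-6(2H)-one
Product: 17 (2R,3S,3aR)-3-methyl-3a-(prop-2-en-1-yl)-2-(3,4,5-trimethoxyphenyl)-3,3a,4,5-tetrahydro-1-benzofuran-6(2H)-one, via N-allylic sulfonylhydrazine 15 (not isolated), via allylic diazene 16 (not isolated)
Conditions: 2-nitrobenzenesulfonohydrazide, PPh3, DEAD, THF, −30 °C → rt
Reagents that add atoms: none
Why: Mitsunobu N-alkylation of the sulfonylhydrazide by the primary allylic alcohol, loss of sulfinic acid and retro-ene loss of dinitrogen from the allylic diazene should deliver hydrogen to the carbon attached to C3a and shift the double bond to the chain end (reductive 1,3-transposition), which turns the alkenyl group into the allyl group.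

Step 11
Reactants: 17 (2R,3S,3aR)-3-methyl-3a-(prop-2-en-1-yl)-2-(3,4,5-trimethoxyphenyl)-3,3a,4,5-tetrahydro-1-benzofuran-6(2H)-one
Product: 18 (2R,3S,3aS,5S)-5-hydroxy-3-methyl-3a-(prop-2-en-1-yl)-2-(3,4,5-trimethoxyphenyl)-3,3a,4,5-tetrahydro-1-benzofuran-6(2H)-one
Conditions: KN(SiMe3)2, THF, −78 °C; 2-(benzenesulfonyl)-3-phenyloxaziridine; AcOH
Reagents that add atoms: 2-(benzenesulfonyl)-3-phenyloxaziridine, O=S(=O)(N1OC1c1ccccc1)c1ccccc1
Why: Kinetic deprotonation of the vinylogous ester occurs at the α′ carbon C5 (Stork–Danheiser regiochemistry) and electrophilic hydroxylation of the enolate by the oxaziridine should take place on the face opposite the pseudo-axial C3a allyl group, giving the hydroxy ketone with oxygen trans to the allyl group.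

Step 12
Reactants: 18 (2R,3S,3aS,5S)-5-hydroxy-3-methyl-3a-(prop-2-en-1-yl)-2-(3,4,5-trimethoxyphenyl)-3,3a,4,5-tetrahydro-1-benzofuran-6(2H)-one
Product: 19 (2R,3S,3aS,5S)-5-methoxy-3-methyl-3a-(prop-2-en-1-yl)-2-(3,4,5-trimethoxyphenyl)-3,3a,4,5-tetrahydro-1-benzofuran-6(2H)-one
Conditions: Ag2O, MeI, MeCN, rt, dark
Reagents that add atoms: iodomethane, CI
Why: Silver-oxide-mediated O-methylation (Purdie methylation) etherifies the α-hydroxy ketone under non-basic conditions, so that neither the vinylogous ester nor the stereocentres are disturbed.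

Step 13
Reactants: 19 (2R,3S,3aS,5S)-5-methoxy-3-methyl-3a-(prop-2-en-1-yl)-2-(3,4,5-trimethoxyphenyl)-3,3a,4,5-tetrahydro-1-benzofuran-6(2H)-one
Product: 21 (2R,3S,3aS,5R)-5-methoxy-3-methyl-3a-(prop-2-en-1-yl)-2-(3,4,5-trimethoxyphenyl)-3,3a,4,5-tetrahydro-1-benzofuran-6(2H)-one, via lithium enolate 20 (not isolated)
Conditions: LiN(i-Pr)2, THF, −78 °C; then 2,6-di-tert-butyl-4-methylphenol, −78 °C
Reagents that add atoms: none
Why: Deprotonation at C5 gives the planar α′ enolate, and kinetic C-protonation by the hindered phenol from the face opposite the pseudo-axial allyl group should place the new hydrogen trans and the methoxy group cis to the allyl group, which is the less stable 5R configuration of the target (enolate protonation under kinetic control).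

Compound list
1 | (S)-but-3-yn-2-ol | C#C[C@H](C)O | starting material
2 | (S)-but-3-yn-2-yl methanesulfonate | C#C[C@H](C)OS(C)(=O)=O | intermediate
3 | (aR)-tributyl(buta-1,2-dien-1-yl)stannane (M helicity) | [H]C(C)=[C@@]=C([H])[Sn](CCCC)(CCCC)CCCC | intermediate
4 | 3,4,5-trimethoxybenzaldehyde | COc1cc(C=O)cc(OC)c1OC | starting material
5 | (1R,2S)-2-methyl-1-(3,4,5-trimethoxyphenyl)but-3-yn-1-ol (syn) | O[C@@H](c1cc(OC)c(OC)c(OC)c1)[C@@H](C)C#C | intermediate
6 | tert-butyl(dimethyl)(prop-2-en-1-yloxy)silane | C=CCO[Si](C)(C)C(C)(C)C | starting material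
7 | (1R,2S)-2-methyl-3-methylidene-1-(3,4,5-trimethoxyphenyl)pent-4-en-1-ol | O[C@@H](c1cc(OC)c(OC)c(OC)c1)[C@@H](C)C(=C)C=C | intermediate (not isolated)
8 | (1R,2S,4E)-6-{[tert-butyl(dimethyl)silyl]oxy}-2-methyl-3-methylidene-1-(3,4,5-trimethoxyphenyl)hex-4-en-1-ol | O[C@@H](c1cc(OC)c(OC)c(OC)c1)[C@@H](C)C(=C)/C=C/CO[Si](C)(C)C(C)(C)C | intermediate
9 | (1R,2S)-2-{1-[(1E)-3-{[tert-butyl(dimethyl)silyl]oxy}prop-1-en-1-yl]cyclopropyl}-1-(3,4,5-trimethoxyphenyl)propan-1-ol | O[C@@H](c1cc(OC)c(OC)c(OC)c1)[C@@H](C)C1(/C=C/CO[Si](C)(C)C(C)(C)C)CC1 | intermediate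
10 | {[(1R,2S)-2-{1-[(1E)-3-{[tert-butyl(dimethyl)silyl]oxy}prop-1-en-1-yl]cyclopropyl}-1-(3,4,5-trimethoxyphenyl)propyl]oxy}(chloro)di(propan-2-yl)silane | Cl[Si](C(C)C)(C(C)C)O[C@@H](c1cc(OC)c(OC)c(OC)c1)[C@@H](C)C1(/C=C/CO[Si](C)(C)C(C)(C)C)CC1 | intermediate (not isolated)
11 | {[(1R,2S)-2-{1-[(1E)-3-{[tert-butyl(dimethyl)silyl]oxy}prop-1-en-1-yl]cyclopropyl}-1-(3,4,5-trimethoxyphenyl)propyl]oxy}(ethynyl)di(propan-2-yl)silane | C#C[Si](C(C)C)(C(C)C)O[C@@H](c1cc(OC)c(OC)c(OC)c1)[C@@H](C)C1(/C=C/CO[Si](C)(C)C(C)(C)C)CC1 | intermediate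
12 | (3R,4S,4aR)-4a-[(1E)-3-{[tert-butyl(dimethyl)silyl]oxy}prop-1-en-1-yl]-4-methyl-1,1-di(propan-2-yl)-3-(3,4,5-trimethoxyphenyl)-1,3,4,4a,5,6-hexahydro-7H-2,1-benzoxasilin-7-one (cyclohexenone fused to the six-membered C–Si–O ring; aryl, methyl and alkenyl groups mutually cis) | CC(C)(C)[Si](C)(C)OC/C=C/[C@@]12CCC(=O)C=C1[Si](C(C)C)(C(C)C)O[C@@H](c3cc(OC)c(OC)c(OC)c3)[C@H]2C | intermediate
13 | (4R)-4-[(1E)-3-hydroxyprop-1-en-1-yl]-4-[(1R,2S)-1-hydroxy-1-(3,4,5-trimethoxyphenyl)propan-2-yl]cyclohexane-1,3-dione | OC/C=C/[C@]1(CCC(=O)CC1=O)[C@H](C)[C@@H](O)c1cc(OC)c(OC)c(OC)c1 | intermediate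
14 | (2R,3S,3aR)-3a-[(1E)-3-hydroxyprop-1-en-1-yl]-3-methyl-2-(3,4,5-trimethoxyphenyl)-3,3a,4,5-tetrahydro-1-benzofuran-6(2H)-one | OC/C=C/[C@@]12CCC(=O)C=C1O[C@@H](c3cc(OC)c(OC)c(OC)c3)[C@H]2C | intermediate
15 | N-{(2E)-3-[(2R,3S,3aR)-3-methyl-6-oxo-2-(3,4,5-trimethoxyphenyl)-2,3,4,5-tetrahydro-1-benzofuran-3a(6H)-yl]prop-2-en-1-yl}-2-nitrobenzenesulfonohydrazide | NN(C/C=C/[C@@]12CCC(=O)C=C1O[C@@H](c3cc(OC)c(OC)c(OC)c3)[C@H]2C)S(=O)(=O)c1ccccc1[N+](=O)[O-] | intermediate (not isolated)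
16 | (2R,3S,3aR)-3a-[(1E)-3-diazenylprop-1-en-1-yl]-3-methyl-2-(3,4,5-trimethoxyphenyl)-3,3a,4,5-tetrahydro-1-benzofuran-6(2H)-one | N=NC/C=C/[C@@]12CCC(=O)C=C1O[C@@H](c3cc(OC)c(OC)c(OC)c3)[C@H]2C | intermediate (not isolated)
17 | (2R,3S,3aR)-3-methyl-3a-(prop-2-en-1-yl)-2-(3,4,5-trimethoxyphenyl)-3,3a,4,5-tetrahydro-1-benzofuran-6(2H)-one | C=CC[C@@]12CCC(=O)C=C1O[C@@H](c3cc(OC)c(OC)c(OC)c3)[C@H]2C | intermediate
18 | (2R,3S,3aS,5S)-5-hydroxy-3-methyl-3a-(prop-2-en-1-yl)-2-(3,4,5-trimethoxyphenyl)-3,3a,4,5-tetrahydro-1-benzofuran-6(2H)-one (hydroxyl trans to allyl) | C=CC[C@@]12C[C@H](O)C(=O)C=C1O[C@@H](c3cc(OC)c(OC)c(OC)c3)[C@H]2C | intermediate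
19 | (2R,3S,3aS,5S)-5-methoxy-3-methyl-3a-(prop-2-en-1-yl)-2-(3,4,5-trimethoxyphenyl)-3,3a,4,5-tetrahydro-1-benzofuran-6(2H)-one (C5 epimer of the target) | C=CC[C@@]12C[C@H](OC)C(=O)C=C1O[C@@H](c3cc(OC)c(OC)c(OC)c3)[C@H]2C | intermediate
20 | lithium enolate of 19 (C5=C6–OLi) | C=CC[C@@]12CC(OC)=C(O[Li])C=C1O[C@@H](c3cc(OC)c(OC)c(OC)c3)[C@H]2C | intermediate (not isolated)
21 | (2R,3S,3aS,5R)-5-methoxy-3-methyl-3a-(prop-2-en-1-yl)-2-(3,4,5-trimethoxyphenyl)-3,3a,4,5-tetrahydro-1-benzofuran-6(2H)-one | C=CC[C@@]12C[C@@H](OC)C(=O)C=C1O[C@@H](c3cc(OC)c(OC)c(OC)c3)[C@H]2C | target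

Total step count: 13
Longest linear sequence: 13 steps (from 1; compounds 4 and 6 are purchased)

Steps most likely to fail

Step 7 (key step). What may go wrong: alkyne insertion through the six-membered silyl ether tether may be slow, so that closure without CO uptake or catalyst decay competes, and facial selectivity at C3a may be low. Fallback: the tether atom is changed from silicon to oxygen. The fallback sets out from 9. KH and trichloroethene in THF should give the (E)-1,2-dichlorovinyl ether F1. n-BuLi (−78 °C, then MeOH) should convert it into the ethynyl ether F2. The same [Rh(CO)2Cl]2/CO cycloaddition, now through the five-membered tether and run at the lowest workable temperature because benzylic alkynyl ethers are heat-sensitive, should give the silyl-protected vinylogous ester F3 directly, with the enol ether oxygen already in place. Bu4NF then frees the allylic alcohol, and the route is rejoined at 14.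

Step 13. What may go wrong: protonation on oxygen followed by equilibration of the enol, or unselective C-protonation, would return the more stable trans isomer. Fallback: C5 is inverted by substitution instead of protonation. The fallback sets out from 18. A Mitsunobu reaction (PPh3, DIAD, 4-nitrobenzoic acid, toluene) should give the inverted 4-nitrobenzoate F6. Brief methanolysis (K2CO3, MeOH, 0 °C) should give the cis hydroxy ketone F7. Ag2O/MeI as in step 12 then gives 21 directly.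

Step 5. What may go wrong: the zinc carbenoid may also attack the disubstituted alkene next to the silyloxy group, or both alkenes. Fallback: the cyclopropane is made before the second alkene exists. The fallback sets out from 5. Copper-catalysed α-selective protoboration (CuCl, 1,3-dimesitylimidazolinium chloride, NaOt-Bu, B2pin2, MeOH, THF) should give the 1,1-disubstituted alkenylboronate F4. Simmons–Smith cyclopropanation (Et2Zn, CH2I2) of its only alkene should give the cyclopropylboronate F5. Suzuki–Miyaura coupling with (E)-tert-butyl[(3-iodoprop-2-en-1-yl)oxy]dimethylsilane (Pd(OAc)2, RuPhos, K3PO4, toluene/water) rejoins the route at 9.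

Further compounds
F1 | step 7 | tert-butyl{[(2E)-3-(1-{(1R,2S)-1-[(E)-1,2-dichloroethenyl]oxy-1-(3,4,5-trimethoxyphenyl)propan-2-yl}cyclopropyl)prop-2-en-1-yl]oxy}dimethylsilane | Cl/C=C(/Cl)O[C@@H](c1cc(OC)c(OC)c(OC)c1)[C@@H](C)C1(/C=C/CO[Si](C)(C)C(C)(C)C)CC1
F2 | step 7 | tert-butyl{[(2E)-3-(1-{(1R,2S)-1-(ethynyloxy)-1-(3,4,5-trimethoxyphenyl)propan-2-yl}cyclopropyl)prop-2-en-1-yl]oxy}dimethylsilane | C#CO[C@@H](c1cc(OC)c(OC)c(OC)c1)[C@@H](C)C1(/C=C/CO[Si](C)(C)C(C)(C)C)CC1
F3 | step 7 | (2R,3S,3aR)-3a-[(1E)-3-{[tert-butyl(dimethyl)silyl]oxy}prop-1-en-1-yl]-3-methyl-2-(3,4,5-trimethoxyphenyl)-3,3a,4,5-tetrahydro-1-benzofuran-6(2H)-one | CC(C)(C)[Si](C)(C)OC/C=C/[C@@]12CCC(=O)C=C1O[C@@H](c3cc(OC)c(OC)c(OC)c3)[C@H]2C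
F4 | step 5 | (1R,2S)-2-methyl-3-(4,4,5,5-tetramethyl-1,3,2-dioxaborolan-2-yl)-1-(3,4,5-trimethoxyphenyl)but-3-en-1-ol | O[C@@H](c1cc(OC)c(OC)c(OC)c1)[C@@H](C)C(=C)B1OC(C)(C)C(C)(C)O1
F5 | step 5 | (1R,2S)-2-[1-(4,4,5,5-tetramethyl-1,3,2-dioxaborolan-2-yl)cyclopropyl]-1-(3,4,5-trimethoxyphenyl)propan-1-ol | O[C@@H](c1cc(OC)c(OC)c(OC)c1)[C@@H](C)C1(CC1)B1OC(C)(C)C(C)(C)O1
F6 | step 13 | (2R,3S,3aS,5R)-3-methyl-6-oxo-3a-(prop-2-en-1-yl)-2-(3,4,5-trimethoxyphenyl)-2,3,3a,4,5,6-hexahydro-1-benzofuran-5-yl 4-nitrobenzoate | C=CC[C@@]12C[C@@H](OC(=O)c4ccc(cc4)[N+](=O)[O-])C(=O)C=C1O[C@@H](c3cc(OC)c(OC)c(OC)c3)[C@H]2C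
F7 | step 13 | (2R,3S,3aS,5R)-5-hydroxy-3-methyl-3a-(prop-2-en-1-yl)-2-(3,4,5-trimethoxyphenyl)-3,3a,4,5-tetrahydro-1-benzofuran-6(2H)-one | C=CC[C@@]12C[C@@H](O)C(=O)C=C1O[C@@H](c3cc(OC)c(OC)c(OC)c3)[C@H]2C
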